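**Plan**

1. Numbering: phthalide = 2-benzofuran-1(3H)-one (C1 carbonyl, C3 methylene, aromatic C4–C7); the side chain is C1′–C12′, counted from the O-bound CH2.
2. Cuts: after removal of two silyl groups, the C1′–C2′ and C3′–CH3 bonds are cut in one operation, leaving a terminal alkyne, Me3Al and an aryloxymethyl chloride.
3. Enabling feature: the ether oxygen on aromatic C5 of the benzene ring makes C1′ an α-oxygenated, oxocarbenium-type carbon (ArO–CH2–Cl). C2′=C3′ is an E trisubstituted alkene with CH3 on C3′, the pattern left by syn methylmetalation of a terminal alkyne.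
4. Chain half, forward: (E)-geranylacetone, hydration of the terminal alkene, triethylsilyl ether, methyl ketone to alkyne.
5. Ring half, forward: gallate ester, 4-O-CH2SMe (the future C1′), ortho-formylation, reduction that closes the lactone (the only ring formed), TBS ether, chlorinolysis to the chloromethyl ether; then union and desilylation.
6. Stereochemistry: the target has no stereocentre; C6′=C7′ (E) comes from geranylacetone, and C2′=C3′ (E) from syn carboalumination followed by substitution at carbon with retention.

Key step: step 10

Remark: geranylacetone is taken as the single E isomer (a mixed-isomer grade would first be enriched); the bromohydrin of step 1 is racemic at C9 and that centre is erased in step 2.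

**Route**

Step 1
Reactants: 1 (E)-geranylacetone, (5E)-6,10-dimethylundeca-5,9-dien-2-one
Product: 2 (5E)-9-bromo-10-hydroxy-6,10-dimethylundec-5-en-2-one (racemic at C9)
Conditions: NBS (1.1 equiv), THF–H2O, 0 °C
Reagents that add atoms: N-bromosuccinimide, O=C1CCC(=O)N1Br; water, O
Why: Bromohydrin formation in aqueous THF should take place at the terminal, most exposed isopropylidene alkene of the polyprenyl chain, with water opening the bromonium ion at the tertiary carbon (Markovnikov), while the ketone and the internal alkene stay untouched.

Step 2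
Reactants: 2 (5E)-9-bromo-10-hydroxy-6,10-dimethylundec-5-en-2-one
Product: 3 (5E)-10-hydroxy-6,10-dimethylundec-5-en-2-one
Conditions: Bu3SnH, AIBN (cat.), PhMe, 80 °C
Reagents that add atoms: none
Why: Radical chain dehalogenation replaces the secondary bromide by hydrogen, since the C9 radical has only 4-exo or 5-endo cyclisation paths to the C5 alkene and a β-hydroxyl is not expelled from a radical.

Step 3
Reactants: 3 (5E)-10-hydroxy-6,10-dimethylundec-5-en-2-one
Product: 4 (5E)-6,10-dimethyl-10-(triethylsilyloxy)undec-5-en-2-one
Conditions: Et3SiOTf, 2,6-lutidine, CH2Cl2, −78 °C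
Reagents that add atoms: triethylsilyl trifluoromethanesulfonate, CC[Si](CC)(CC)OS(=O)(=O)C(F)(F)F
Why: Silyl triflate silylation of the tertiary alcohol at −78 °C is far faster than enol silylation of the ketone, and the triethylsilyl ether keeps the oxygen out of the phosphorylation of step 4 and out of reach of the oxocarbenium ion in step 10.

Step 4
Reactants: 4 (5E)-6,10-dimethyl-10-(triethylsilyloxy)undec-5-en-2-one
Product: 6 triethyl{[(6E)-2,6-dimethylundec-6-en-10-yn-2-yl]oxy}silane, via diethyl enol phosphate 5 (not isolated)
Conditions: LiN(iPr)2 (1.1 equiv), THF, −78 °C; ClP(O)(OEt)2, −78 °C to rt; LiN(iPr)2 (2.3 equiv), THF, −78 °C to rt; H2O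
Reagents that add atoms: none
Why: This is the enol phosphate route from methyl ketones to terminal alkynes, in which kinetic deprotonation at the methyl group and O-phosphorylation are followed by amide-induced β-elimination, the excess base holding the product as its acetylide so that it does not isomerise.

Step 5
Reactants: 7 methyl 3,4-dihydroxy-5-methoxybenzoate; 8 chloromethyl methyl sulfide
Product: 9 methyl 3-hydroxy-5-methoxy-4-[(methylsulfanyl)methoxy]benzoate
Conditions: NaHCO3 (1.2 equiv), NaI (cat.), DMF, 40 °C
Reagents that add atoms: none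
Why: In this Williamson etherification the weak base deprotonates only the 4-OH, which is para to the ester and the most acidic, and iodide catalysis (Finkelstein exchange) makes the sluggish chloride reactive enough.

Step 6
Reactants: 9 methyl 3-hydroxy-5-methoxy-4-[(methylsulfanyl)methoxy]benzoate
Product: 10 methyl 2-formyl-3-hydroxy-5-methoxy-4-[(methylsulfanyl)methoxy]benzoate
Conditions: MgCl2, Et3N, (CH2O)n, MeCN, reflux; dilute aq. HCl work-up
Reagents that add atoms: paraformaldehyde (as formaldehyde), C=O
Why: In the magnesium-mediated ortho-formylation of phenols the magnesium phenoxide of the 3-OH delivers formaldehyde to C2, its only free ortho position, and a second formaldehyde oxidises the benzylic alkoxide to the aldehyde, so the position para to the phenol is not attacked.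

Step 7
Reactants: 10 methyl 2-formyl-3-hydroxy-5-methoxy-4-[(methylsulfanyl)methoxy]benzoate
Product: 12 4-hydroxy-6-methoxy-5-[(methylsulfanyl)methoxy]phthalide, via hydroxymethyl benzoate 11 (not isolated)
Conditions: NaBH4, THF–MeOH, 0 °C; then aq. HCl to pH 3, rt
Reagents that add atoms: none
Why: Borohydride reduction gives a benzylic alcohol ortho to the methyl ester, which closes the five-membered lactone by intramolecular transesterification (phthalide formation).

Step 8
Reactants: 12 4-hydroxy-6-methoxy-5-[(methylsulfanyl)methoxy]phthalide
Product: 13 4-(tert-butyldimethylsilyloxy)-6-methoxy-5-[(methylsulfanyl)methoxy]phthalide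
Conditions: TBSCl, imidazole, DMF, rt
Reagents that add atoms: tert-butyldimethylsilyl chloride, CC(C)(C)[Si](C)(C)Cl
Why: Imidazole-promoted silylation masks the only free phenol before the chlorination and the organoaluminium step, and silyl migration is impossible because O5 is already alkylated.

Step 9
Reactants: 13 4-(tert-butyldimethylsilyloxy)-6-methoxy-5-[(methylsulfanyl)methoxy]phthalide
Product: 14 4-(tert-butyldimethylsilyloxy)-5-(chloromethoxy)-6-methoxyphthalide
Conditions: SO2Cl2 (1.0 equiv), CH2Cl2, −40 to 0 °C; volatiles removed in vacuo; used crude at once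
Reagents that add atoms: sulfuryl chloride, O=S(=O)(Cl)Cl
Why: Chlorinolysis of the O,S-acetal (S-chlorination, then collapse of the chlorosulfonium ion with loss of MeSCl) is the established way to aryl chloromethyl ethers and should be much faster than chlorination of the acyl-deactivated ring.

Step 10
Reactants: 6 triethyl{[(6E)-2,6-dimethylundec-6-en-10-yn-2-yl]oxy}silane; 15 trimethylaluminium; 14 4-(tert-butyldimethylsilyloxy)-5-(chloromethoxy)-6-methoxyphthalide
Product: 17 4-(tert-butyldimethylsilyloxy)-6-methoxy-5-{[(2E,6E)-3,7,11-trimethyl-11-(triethylsilyloxy)dodeca-2,6-dien-1-yl]oxy}phthalide, via (E)-alkenyldimethylalane 16 (not isolated)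
Conditions: 6 (1.2 equiv), Me3Al (2.4 equiv), Cp2ZrCl2 (0.25 equiv), CH2Cl2, 0 °C to rt; volatiles and excess Me3Al removed in vacuo; 14 (1.0 equiv), CH2Cl2, −30 to 0 °C; cold aq. potassium sodium tartrate
Reagents that add atoms: none
Why: Proposed new method: Cp2ZrCl2-catalysed methylalumination adds CH3 and AlMe2 syn across the triple bond of 6, methyl to the internal carbon, which forms the C3′–CH3 bond and fixes C2′=C3′ as E, while the remote trisubstituted alkene and the tertiary silyl ether do not react. The Lewis-acidic aluminium then abstracts chloride from 14 to give an aryloxymethyl oxocarbenium chloroaluminate ion pair, which the alkenyl carbon captures at the aluminium-bearing position with retention of geometry (C1′–C2′ bond). The closest known reaction is the alkylation of such (E)-2-methylalkenyldimethylalanes with chloromethyl methyl ether to (E)-allylic methyl ethers, whereas an aryl chloromethyl ether has not been used as the electrophile. No ring is closed and no stereocentre is made, the only stereochemical element being the E alkene, which is controlled by syn addition and retentive substitution. The step needs alkenyl transfer to outrun methyl transfer and attack on the lactone, which is secured by stripping the excess Me3Al before 14 is added, by the higher transfer aptitude of the alkenyl group on aluminium and by working at or below 0 °C. The two ortho substituents (OTBS and OMe) twist the O5–CH2 bond out of the ring plane so that the oxygen lone pair supports ionisation despite the electron-poor phthalide, and an immediate cold tartrate quench protects the acid-sensitive allyl aryl ether.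

Step 11
Reactants: 17 4-(tert-butyldimethylsilyloxy)-6-methoxy-5-{[(2E,6E)-3,7,11-trimethyl-11-(triethylsilyloxy)dodeca-2,6-dien-1-yl]oxy}phthalide
Product: 18 Farnesylemefuranone E, 4-hydroxy-5-{[(2E,6E)-11-hydroxy-3,7,11-trimethyldodeca-2,6-dien-1-yl]oxy}-6-methoxyphthalide
Conditions: Bu4NF (3 equiv), THF, 0 °C to rt
Reagents that add atoms: none
Why: Fluoride-induced desilylation should cleave the aryl silyl ether quickly and the tertiary triethylsilyl ether on warming, conditions under which the lactone, the allyl aryl ether and both E alkenes are stable.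

**Compound list**

1 | (E)-geranylacetone, (5E)-6,10-dimethylundeca-5,9-dien-2-one | CC(=O)CC/C=C(\C)CCC=C(C)C | starting material
2 | (5E)-9-bromo-10-hydroxy-6,10-dimethylundec-5-en-2-one (racemic) | CC(=O)CC/C=C(\C)CCC(Br)C(C)(C)O | intermediate
3 | (5E)-10-hydroxy-6,10-dimethylundec-5-en-2-one | CC(=O)CC/C=C(\C)CCCC(C)(C)O | intermediate
4 | (5E)-6,10-dimethyl-10-(triethylsilyloxy)undec-5-en-2-one | CC(=O)CC/C=C(\C)CCCC(C)(C)O[Si](CC)(CC)CC | intermediate
5 | diethyl (5E)-6,10-dimethyl-10-(triethylsilyloxy)undeca-1,5-dien-2-yl phosphate | C=C(CC/C=C(\C)CCCC(C)(C)O[Si](CC)(CC)CC)OP(=O)(OCC)OCC | intermediate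
6 | triethyl{[(6E)-2,6-dimethylundec-6-en-10-yn-2-yl]oxy}silane | C#CCC/C=C(\C)CCCC(C)(C)O[Si](CC)(CC)CC | intermediate
7 | methyl 3,4-dihydroxy-5-methoxybenzoate | COC(=O)c1cc(O)c(O)c(OC)c1 | starting material
8 | chloromethyl methyl sulfide | CSCCl | starting material
9 | methyl 3-hydroxy-5-methoxy-4-[(methylsulfanyl)methoxy]benzoate | COC(=O)c1cc(O)c(OCSC)c(OC)c1 | intermediate
10 | methyl 2-formyl-3-hydroxy-5-methoxy-4-[(methylsulfanyl)methoxy]benzoate | COC(=O)c1cc(OC)c(OCSC)c(O)c1C=O | intermediate
11 | methyl 3-hydroxy-2-(hydroxymethyl)-5-methoxy-4-[(methylsulfanyl)methoxy]benzoate | COC(=O)c1cc(OC)c(OCSC)c(O)c1CO | intermediate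
12 | 4-hydroxy-6-methoxy-5-[(methylsulfanyl)methoxy]phthalide | COc1cc2c(c(O)c1OCSC)COC2=O | intermediate
13 | 4-(tert-butyldimethylsilyloxy)-6-methoxy-5-[(methylsulfanyl)methoxy]phthalide | COc1cc2c(c(O[Si](C)(C)C(C)(C)C)c1OCSC)COC2=O | intermediate
14 | 4-(tert-butyldimethylsilyloxy)-5-(chloromethoxy)-6-methoxyphthalide | COc1cc2c(c(O[Si](C)(C)C(C)(C)C)c1OCCl)COC2=O | intermediate
15 | trimethylaluminium | C[Al](C)C | starting material
16 | dimethyl[(1E,5E)-2,6,10-trimethyl-10-(triethylsilyloxy)undeca-1,5-dien-1-yl]alane | C[Al](C)/C=C(\C)CC/C=C(\C)CCCC(C)(C)O[Si](CC)(CC)CC | intermediate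
17 | 4-(tert-butyldimethylsilyloxy)-6-methoxy-5-{[(2E,6E)-3,7,11-trimethyl-11-(triethylsilyloxy)dodeca-2,6-dien-1-yl]oxy}phthalide | COc1cc2c(c(O[Si](C)(C)C(C)(C)C)c1OC/C=C(\C)CC/C=C(\C)CCCC(C)(C)O[Si](CC)(CC)CC)COC2=O | intermediate
18 | Farnesylemefuranone E | COc1cc2c(c(O)c1OC/C=C(\C)CC/C=C(\C)CCCC(C)(C)O)COC2=O | target

**Count and risks**

Total step count: 11 (steps 1–4 chain half, steps 5–9 ring half, steps 10–11 union and deprotection).
Longest linear sequence: 7 steps (from 7 through steps 5–11 to 18).

Steps most likely to fail:

1. Step 10 (Proposed new method). Ionisation of the aryl chloromethyl ether may be too slow, so that methyl transfer from aluminium, Lewis-acid cleavage of the newly formed allyl aryl ether or decomposition of the chloride competes with alkenyl transfer. The fallback uses known chemistry only; it sets out from 6 and 12 and returns to the route at 18. Alkyne 6 is methylaluminated as before to alane 16, which is converted with n-BuLi into lithium butyl(dimethyl)[(1E,5E)-2,6,10-trimethyl-10-(triethylsilyloxy)undeca-1,5-dien-1-yl]aluminate F1 and trapped with paraformaldehyde to give (2E,6E)-3,7,11-trimethyl-11-(triethylsilyloxy)dodeca-2,6-dien-1-ol F2. An Appel reaction (CBr4, PPh3, CH2Cl2, 0 °C) turns this into (2E,6E)-1-bromo-3,7,11-trimethyl-11-(triethylsilyloxy)dodeca-2,6-diene F3. In parallel the methylthiomethyl group of 12 is removed with HgCl2 and CaCO3 in aqueous MeCN to give 4,5-dihydroxy-6-methoxyphthalide F4. Its 5-OH, para to the lactone carbonyl and therefore the more acidic, is alkylated by F3 with NaHCO3 in DMF to give 4-hydroxy-6-methoxy-5-{[(2E,6E)-3,7,11-trimethyl-11-(triethylsilyloxy)dodeca-2,6-dien-1-yl]oxy}phthalide F5. Bu4NF in THF then removes the triethylsilyl group to give 18. The C1′–C2′ bond is then made at the alane stage with formaldehyde, and the ether by classical O-alkylation.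

2. Step 6. Electrophilic attack at C2, wedged between the phenol and the ester of an electron-poor ring, may be slow, and prolonged heating with formaldehyde invites over-reaction; partial lactonisation at the hydroxymethyl stage would be harmless because it also leads to 12. The fallback sets out from 9 and returns at 12. A boron-templated ortho-hydroxymethylation (PhB(OH)2, (CH2O)n, cat. EtCO2H, PhMe, reflux with water removal) delivers formaldehyde intramolecularly and gives methyl 7-methoxy-8-[(methylsulfanyl)methoxy]-2-phenyl-4H-1,3,2-benzodioxaborinine-5-carboxylate F6. Exchange of the boron onto propane-1,3-diol frees hydroxymethyl benzoate 11, which lactonises to 12. The aldehyde oxidation level and the hydride reduction are bypassed.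

3. Step 9. Electrophilic chlorine or the sulfenyl chloride formed may attack aromatic C7 (ortho to OMe, para to the silyloxy group), adventitious HCl may remove the silyl ether, and the chloromethyl ether may hydrolyse on handling. The fallback sets out from 13 and returns at 14. The methylthiomethyl group is removed with HgCl2 and CaCO3 in aqueous MeCN to give 4-(tert-butyldimethylsilyloxy)-5-hydroxy-6-methoxyphthalide F7. This phenol, flanked by two ortho substituents, is O-chloromethylated with excess bromochloromethane and NaH in THF, a known way to convert phenols into aryl chloromethyl ethers, to give 14. The phenoxide on O5 is the more stabilised one, so silyl migration from O4 is uphill. No electrophilic chlorine or sulfur species is present in this variant.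

**Further compounds**

F1 | step 10 | lithium butyl(dimethyl)[(1E,5E)-2,6,10-trimethyl-10-(triethylsilyloxy)undeca-1,5-dien-1-yl]aluminate | [Li+].CCCC[Al-](C)(C)/C=C(\C)CC/C=C(\C)CCCC(C)(C)O[Si](CC)(CC)CC
F2 | step 10 | (2E,6E)-3,7,11-trimethyl-11-(triethylsilyloxy)dodeca-2,6-dien-1-ol | OC/C=C(\C)CC/C=C(\C)CCCC(C)(C)O[Si](CC)(CC)CC
F3 | step 10 | (2E,6E)-1-bromo-3,7,11-trimethyl-11-(triethylsilyloxy)dodeca-2,6-diene | BrC/C=C(\C)CC/C=C(\C)CCCC(C)(C)O[Si](CC)(CC)CC
F4 | step 10 | 4,5-dihydroxy-6-methoxyphthalide | COc1cc2c(c(O)c1O)COC2=O
F5 | step 10 | 4-hydroxy-6-methoxy-5-{[(2E,6E)-3,7,11-trimethyl-11-(triethylsilyloxy)dodeca-2,6-dien-1-yl]oxy}phthalide | COc1cc2c(c(O)c1OC/C=C(\C)CC/C=C(\C)CCCC(C)(C)O[Si](CC)(CC)CC)COC2=O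
F6 | step 6 | methyl 7-methoxy-8-[(methylsulfanyl)methoxy]-2-phenyl-4H-1,3,2-benzodioxaborinine-5-carboxylate | COC(=O)c1cc(OC)c(OCSC)c2c1COB(c1ccccc1)O2
F7 | step 9 | 4-(tert-butyldimethylsilyloxy)-5-hydroxy-6-methoxyphthalide | COc1cc2c(c(O[Si](C)(C)C(C)(C)C)c1O)COC2=O
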